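## Analysis of the target

The target is a trans-fused hydrindane (ring B a cyclohexane, ring C a cyclopentane) joined through one CH2 group to ring A, a 4-bromo-3,3-dimethylcyclohexyl acetate. Locants follow the name of 41: C-1 carries the linker, C-3a the angular methyl, C-4 the bromine, C-7 the methyl and the hydroxyl, C-7a is the fusion CH; on ring A, C-1′ is the acetate carbon and C-4′ the CHBr carbon. There are seven stereocentres: five contiguous ones on the hydrindane and two on ring A, which are cis-1,4. In ring B the angular methyl, the fusion hydrogen and the hydroxyl are axial, the bromine is equatorial and cis to the angular methyl; on ring C the linker is trans to C-7. Both bromides are secondary and flanked by quaternary carbons, so they eliminate or are reduced easily and cannot be made by displacement, and the tertiary acetate has to be distinguished from a free tertiary alcohol. The hard points are the C-3a/C-4 pair, the ring A 1,4-relationship (bromine has too small an equatorial preference to steer a remote centre), and the CH2 insulation of the two halves, which forces separate absolute control of each. The strategy rests on one feature: the equatorial bromine at C-4 is antiperiplanar to the C-3a–C-7a bond, the imprint of anti addition of bromine and a migrating carbon across an alkene.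

## Retrosynthetic reasoning

**C-6–C-7 (ring B).** 41 is opened between the ring CH2 and the carbinol carbon to iodo ketone 40. This bond is cut last so that the free tertiary alcohol appears only after the tertiary acetate is in place; the forward reductive Barbier closure must spare two secondary bromides and put the hydroxyl axial.

**Functional group adjustment.** 40 comes from hydroxy ketone 39 and this from 38, in which the acetyl group is a dioxolane and the primary alcohol a silyl ether. Both masks fall together in acid.

**Ring C carbonyl.** 38 lacks a ketone at C-3 that the ring construction leaves behind; it is traced to alkene 37, enol triflate 36 and ketone 34. Removal through the enol triflate avoids tin hydride or dissolving-metal conditions that would attack C–Br bonds.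

**C-1–CH2 (fragment union).** 34 is cut between C-1 and the linker carbon into enone 19 and iodide 33. A radical is used because a carbanion at this carbon would expel the β-oxygen; the forward addition must occur anti to the dioxolanyl group at the neighbouring carbon.

**Enone.** 19 is the dehydrogenation product of cyclopentanone 17, which can enolise on one side only.

**C-3a–C-7a and C-4–Br (key disconnection).** 17 is traced to alkenylcyclobutanol 16 by reversing a bromonium-triggered 1,2-shift. One step makes the quaternary carbon, the neighbouring bromide and ring C, with no substitution at a neopentyl carbon. The forward step has to choose the alkene face so that the bromoalkyl arm ends trans to the dioxolane.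

**Carbinol.** 16 is cut at the carbinol–alkenyl bond into cyclobutanone 10 and alkenyl iodide 14; 14 comes from silyl ether 12 and alkynol 11 by syn hydrometalation.

**Cyclobutanone.** 10 is cut across the four-membered ring into amide 6 and ethene 7 (keteniminium [2+2]); the chiral amine 2 in 6 sets the only stereocentre. 6 comes from 4 and diol 5, and 4 from 1 and 2.

**Ring A oxygenation.** 33 is traced through iodohydrin 32 and diol 31 to epoxy alcohol 30 and allylic alcohol 29. The tertiary C–O bond is made by a reagent-controlled epoxidation, because no substrate bias relates it to the remote bromide; applied to racemic 29 it gives separable diastereomers, which fixes both the 1,4-relationship and the absolute configuration.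

**Ring A skeleton.** 29 comes from enol triflate 28 and ketone 26, and 26 from keto ester 24, which is cut at the bond between the gem-dimethyl carbon and the keto ester carbon to acyclic 23 (bromonium cyclisation, again giving the bromide next to a quaternary carbon). 23 is the alkylation product of 20 with 21.

## Alternatives that were turned down

**Alternative 1:** Ring B is cut at the two bonds from the ring fusion to C-4 and C-7. Forward, the ring-A-bearing (E)-2-methyl enal A2 adds to (1E,3E)-1,4-diacetoxybutadiene A3 under Et2AlCl A4 to give cyclohexene diacetate A1.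
- For it: one convergent Diels–Alder step makes ring B, the quaternary carbon and four contiguous centres with predictable relative configuration, and ring A is attached early. On convergence it is stronger than the chosen route.
- Against it: a β-branched trisubstituted enal and an acid-sensitive diacetoxydiene are a poorly matched pair, and the face is set only by an acyclic allylic centre. Ring C is still open after the cycloaddition. One allylic acetate of A1 must become the equatorial bromide by displacement at a neopentyl-type allylic carbon, where SN2′ and elimination compete.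
- Comparison: the hardest stereodiad is left to a substitution and many refunctionalisation steps follow; the chosen route makes that diad directly by anti addition.

**Alternative 2:** The bonds from C-7a to the future C-1 and from C-3a to the future C-3 are cut on a preformed ring B. Forward, the alkenylaluminium A8 (from ring A alkyne A7 by hydroalumination) adds to enone A6 under Cu(OTf)2 A9 with a chiral carbene ligand, and the enolate is C-allylated to give A5; no ring closes.
- For it: the fusion CH is set by a catalyst and the allylation anti to it gives the trans pair reliably. This is stronger absolute control than an auxiliary-controlled cycloaddition followed by a substrate-controlled shift.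
- Against it: the ring B ketone of A5 must be turned into the equatorial bromide next to the quaternary carbon, again by invertive substitution at a neopentyl centre. Ring C needs metathesis and then a face-selective alkene reduction at C-1 in the presence of bromides. The ring A bromide must survive the hydroalumination.
- Comparison: better control of the fusion, worse access to the bromide; step count after the key step is higher.

**Alternative 3:** Ring A is cut at the bond from the acetate carbon to a ring CH2 and at the enone double bond. Forward, the α-acetoxy aldehyde A11 adds through its enamine with a chiral primary amine such as phenylalanine A13 (L or D, whichever leads to A10 as drawn) to methyl vinyl ketone A12, and aldol condensation gives cyclohexenone A10.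
- For it: the acetate-bearing quaternary carbon is set by a catalyst, independently of the remote hydrindane. On this point it is stronger than the chosen route, which epoxidises a racemate and discards half.
- Against it: A10 presupposes the finished hydrindane, so it does not address the C-3a/C-4 problem. Its enone carbonyl sits at the future CHBr carbon, so gem-dimethylation and conversion of a neopentyl ketone into an equatorial bromide remain. A 4-acyloxycyclohexenone can lose acetic acid and aromatise. The sequence is fully linear.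
- Comparison: the chosen route makes both C–Br bonds by bromonium chemistry and stays convergent.

Key step: step 7

Assumption: the route is written for whichever enantiomer of the pyrrolidine amide delivers (S)-10.

## Route

Step 1
Reactants: 1 2,2,6-trimethyl-4H-1,3-dioxin-4-one; 2 trans-2,5-dimethylpyrrolidine (the antipode that furnishes (S)-10 in step 3)
Product: 4 1-(trans-2,5-dimethylpyrrolidin-1-yl)butane-1,3-dione, via acetylketene 3 (not isolated)
Conditions: PhMe, 110 °C (acetone distilled off)
Reagents that add atoms: none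
Why: Thermal retro-[4+2] of the dioxinone releases acetylketene, which acylates the secondary amine at nitrogen (acetoacetylation); no stereocentre is touched.

Step 2
Reactants: 4 1-(trans-2,5-dimethylpyrrolidin-1-yl)butane-1,3-dione; 5 ethane-1,2-diol
Product: 6 1-(trans-2,5-dimethylpyrrolidin-1-yl)-2-(2-methyl-1,3-dioxolan-2-yl)ethan-1-one
Conditions: TsOH·H2O (cat.), PhH, reflux, Dean–Stark
Reagents that add atoms: none
Why: Acid-catalysed ketalisation of the ketone of a β-keto amide with azeotropic removal of water; the amide carbonyl does not ketalise.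

Step 3
Reactants: 6 1-(trans-2,5-dimethylpyrrolidin-1-yl)-2-(2-methyl-1,3-dioxolan-2-yl)ethan-1-one; 7 ethene
Product: 10 (2S)-2-(2-methyl-1,3-dioxolan-2-yl)cyclobutan-1-one, via keteniminium triflate 8 (not isolated), via cyclobutaniminium triflate 9 (not isolated)
Conditions: Tf2O, 2,4,6-collidine, ClCH2CH2Cl, −20 °C; C2H4 (10 bar), 60 °C; then aq NaHCO3, rt
Reagents that add atoms: water, O
Why: Keteniminium–alkene [2+2] cycloaddition: O-triflation and loss of the α-proton give heterocumulene 8, whose C=C bond adds ethene to give the four-membered iminium salt 9, and buffered hydrolysis frees the ketone and the amine. The C2-symmetric pyrrolidine shields one flank of the keteniminium, so the new CH centre is set under auxiliary control; buffered hydrolysis should leave it and the dioxolane intact.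

Step 4
Reactants: 11 pent-3-yn-1-ol
Product: 12 tert-butyl(dimethyl)(pent-3-yn-1-yloxy)silane
Conditions: TBSCl, imidazole, CH2Cl2, rt
Reagents that add atoms: tert-butyldimethylsilyl chloride, CC(C)(C)[Si](C)(C)Cl
Why: Standard silylation of a primary alcohol; the silyl ether survives organolithium, bromonium and radical steps.

Step 5
Reactants: 12 tert-butyl(dimethyl)(pent-3-yn-1-yloxy)silane
Product: 14 tert-butyl{[(3E)-4-iodopent-3-en-1-yl]oxy}dimethylsilane, via alkenylzirconocene chloride 13 (not isolated)
Conditions: Cp2Zr(H)Cl (2 equiv), THF, 50 °C; then I2, 0 °C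
Reagents that add atoms: iodine, II
Why: Hydrozirconation is a syn addition; with excess Cp2Zr(H)Cl the metal equilibrates to the less hindered, methyl-bearing alkyne carbon, and iodinolysis with retention gives the (E)-2-iodoalkene.

Step 6
Reactants: 14 tert-butyl{[(3E)-4-iodopent-3-en-1-yl]oxy}dimethylsilane; 10 (2S)-2-(2-methyl-1,3-dioxolan-2-yl)cyclobutan-1-one
Product: 16 (1R,2S)-1-[(2E)-5-{[tert-butyl(dimethyl)silyl]oxy}pent-2-en-2-yl]-2-(2-methyl-1,3-dioxolan-2-yl)cyclobutan-1-ol, via alkenyllithium 15 (not isolated)
Conditions: t-BuLi (2 equiv), Et2O, −78 °C; then 10, −78 → −40 °C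
Reagents that add atoms: none
Why: Iodine–lithium exchange keeps the alkene geometry, and the alkenyllithium adds to the strained ketone (1,2-addition) from the face anti to the dioxolanyl group, placing OH cis to it. The carbinol configuration is lost in step 7, so only the alkene geometry and the ring CH centre matter.

Step 7
Reactants: 16 (1R,2S)-1-[(2E)-5-{[tert-butyl(dimethyl)silyl]oxy}pent-2-en-2-yl]-2-(2-methyl-1,3-dioxolan-2-yl)cyclobutan-1-ol
Product: 17 (2R,3S)-2-[(1S)-1-bromo-3-{[tert-butyl(dimethyl)silyl]oxy}propyl]-2-methyl-3-(2-methyl-1,3-dioxolan-2-yl)cyclopentan-1-one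
Conditions: NBS (1.1 equiv), propylene oxide, i-PrOH, −78 → −20 °C, dark
Reagents that add atoms: N-bromosuccinimide, O=C1CCC(=O)N1Br
Why: NBS transfers Br+ to the electron-rich trisubstituted alkene, and as the bromonium ion forms, the cyclobutane bond to the dioxolane-bearing CH, antiperiplanar to the breaking C–Br+ bond, shifts to the methyl-bearing alkene carbon while the carbinol carbon becomes the ketone; this is the known halonium-induced semipinacol ring expansion of 1-alkenylcyclobutanols to 2-substituted cyclopentanones. Ring C therefore closes by ring expansion (a 1,2-alkyl shift from a four- to a five-membered ring, driven by strain release and carbonyl formation), not by an end-on cyclisation. The migrating CH moves suprafacially with retention, so C-3 of 17 keeps the configuration set in step 3. The quaternary carbon and the CHBr carbon are created together: bromine and the migrating carbon add anti across the (E)-alkene, which fixes their relative configuration whichever face reacts. The face is chosen by the substrate: in the reactive rotamers the bulky bromonium terminus avoids the dioxolane on the migrating carbon, so the new bond forms with methyl cis and the bromoalkyl arm trans to the dioxolane, the future trans ring fusion. Two selectivities are needed: migration of the substituted ring carbon over the ring CH2, favoured because the secondary carbon carries more of the developing positive charge, and rearrangement over acid-induced loss of ketal or silyl ether, secured by propylene oxide as HBr scavenger at low temperature.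

Step 8
Reactants: 17 (2R,3S)-2-[(1S)-1-bromo-3-{[tert-butyl(dimethyl)silyl]oxy}propyl]-2-methyl-3-(2-methyl-1,3-dioxolan-2-yl)cyclopentan-1-one
Product: 19 (4S,5R)-5-[(1S)-1-bromo-3-{[tert-butyl(dimethyl)silyl]oxy}propyl]-5-methyl-4-(2-methyl-1,3-dioxolan-2-yl)cyclopent-2-en-1-one, via silyl enol ether 18 (not isolated)
Conditions: LiN(SiMe3)2, TMSCl, THF, −78 °C; then Pd(OAc)2, MeCN, rt
Reagents that add atoms: none
Why: Saegusa–Ito oxidation: only the CH2 side of the ketone can enolise (the other α-carbon is quaternary), so the enone forms regiospecifically. β-Elimination of bromide is impossible because the carbon between carbonyl and CHBr bears no hydrogen.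

Step 9
Reactants: 20 tert-butyl 3-oxobutanoate; 21 1-bromo-3-methylbut-2-ene
Product: 23 tert-butyl 7-methyl-3-oxooct-6-enoate, via dilithium dianion 22 (not isolated)
Conditions: LiN(i-Pr)2 (2.1 equiv), THF, 0 °C; then 21, 0 °C → rt
Reagents that add atoms: none
Why: Alkylation of the acetoacetate dianion at its terminal carbon with the allylic bromide, the classical route to γ-alkylated β-keto esters.

Step 10
Reactants: 23 tert-butyl 7-methyl-3-oxooct-6-enoate
Product: 24 tert-butyl rac-(1S,3S)-3-bromo-2,2-dimethyl-6-oxocyclohexane-1-carboxylate (racemic; cis)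
Conditions: Et2SBr·SbCl5Br (BDSB, 1.05 equiv), MeNO2, −25 °C, 10 min
Reagents that add atoms: bromodiethylsulfonium bromopentachloroantimonate, CC[S+](Br)CC.Cl[Sb-](Cl)(Cl)(Cl)(Cl)Br
Why: Bromonium-initiated cation–olefin cyclisation: Br+ adds to the trisubstituted alkene and the keto ester carbon opens the bromonium ion at its tertiary end through a chair, anti to bromine, so bromine ends on the secondary carbon next to the new quaternary carbon. The product is racemic and its ester-bearing centre is lost in step 11.

Step 11
Reactants: 24 tert-butyl rac-(1S,3S)-3-bromo-2,2-dimethyl-6-oxocyclohexane-1-carboxylate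
Product: 26 (±)-4-bromo-3,3-dimethylcyclohexan-1-one, via keto acid 25 (not isolated)
Conditions: CF3CO2H, CH2Cl2, rt; then PhMe, 80 °C
Reagents that add atoms: none
Why: Acidolysis of the tert-butyl ester and thermal decarboxylation of the β-keto acid; these non-nucleophilic conditions spare the secondary bromide.

Step 12
Reactants: 26 (±)-4-bromo-3,3-dimethylcyclohexan-1-one
Product: 28 (±)-4-bromo-5,5-dimethylcyclohex-1-en-1-yl trifluoromethanesulfonate, via potassium enolate 27 (not isolated)
Conditions: KN(SiMe3)2, THF, −78 °C; then PhNTf2, −78 → 0 °C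
Reagents that add atoms: N-phenylbis(trifluoromethanesulfonimide), O=S(=O)(N(c1ccccc1)S(=O)(=O)C(F)(F)F)C(F)(F)F
Why: Kinetic deprotonation occurs at the CH2 remote from the gem-dimethyl group (the other α-CH2 is neopentyl-hindered), and O-triflation fixes that enolate. At −78 °C the hindered bromide neither eliminates nor alkylates.

Step 13
Reactants: 28 (±)-4-bromo-5,5-dimethylcyclohex-1-en-1-yl trifluoromethanesulfonate
Product: 29 (±)-(4-bromo-5,5-dimethylcyclohex-1-en-1-yl)methanol
Conditions: Bu3SnCH2OH, Pd(PPh3)4 (5 mol%), LiCl, 1,4-dioxane, 95 °C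
Reagents that add atoms: (tributylstannyl)methanol, CCCC[Sn](CCCC)(CCCC)CO
Why: Stille coupling of the enol triflate with the hydroxymethylstannane installs the CH2OH group; unactivated secondary alkyl bromides do not add oxidatively to zerovalent palladium phosphine complexes under these conditions.

Step 14
Reactants: 29 (±)-(4-bromo-5,5-dimethylcyclohex-1-en-1-yl)methanol
Product: 30 [(1R,4S,6R)-4-bromo-3,3-dimethyl-7-oxabicyclo[4.1.0]heptan-1-yl]methanol
Conditions: Ti(Oi-Pr)4 (10 mol%), D-(−)-diethyl tartrate (12 mol%), t-BuOOH, 4 Å MS, CH2Cl2, −20 °C; chromatography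
Reagents that add atoms: tert-butyl hydroperoxide, CC(C)(C)OO
Why: Sharpless asymmetric epoxidation under reagent control: with D-(−)-diethyl tartrate both enantiomers of 29 should be epoxidised on the same absolute face of the allylic alcohol, so the (4S)-enantiomer gives 30 with the oxirane oxygen cis to bromine and the (4R)-enantiomer gives the trans diastereomer, which is removed by chromatography. The racemate is thus turned into separable diastereomers of high enantiomeric purity, and the 1,4-cis relationship that no substrate bias would control is fixed.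

Step 15
Reactants: 30 [(1R,4S,6R)-4-bromo-3,3-dimethyl-7-oxabicyclo[4.1.0]heptan-1-yl]methanol
Product: 31 (1R,4S)-4-bromo-1-(hydroxymethyl)-3,3-dimethylcyclohexan-1-ol
Conditions: i-Bu2AlH (3 equiv), CH2Cl2, −20 → 0 °C
Reagents that add atoms: none
Why: Hydride opening of a 2,3-epoxy alcohol by i-Bu2AlH at the ring CH (the other oxirane carbon is fully substituted) gives the 1,2-diol with the tertiary C–O bond untouched, so the carbinol configuration is kept; alkyl bromides are inert to this reagent.

Step 16
Reactants: 31 (1R,4S)-4-bromo-1-(hydroxymethyl)-3,3-dimethylcyclohexan-1-ol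
Product: 32 (1R,4S)-4-bromo-1-(iodomethyl)-3,3-dimethylcyclohexan-1-ol
Conditions: I2, PPh3, imidazole, CH2Cl2, 0 °C → rt
Reagents that add atoms: iodine, II
Why: Appel-type iodination is selective for the primary hydroxyl; if the oxirane forms transiently by closure of the tertiary hydroxyl, iodide reopens it at the CH2 to the same iodohydrin.

Step 17
Reactants: 32 (1R,4S)-4-bromo-1-(iodomethyl)-3,3-dimethylcyclohexan-1-ol
Product: 33 (1R,4S)-4-bromo-1-(iodomethyl)-3,3-dimethylcyclohexyl acetate
Conditions: Ac2O, Sc(OTf)3 (1 mol%), MeCN, −20 °C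
Reagents that add atoms: acetic anhydride, CC(=O)OC(C)=O
Why: Sc(OTf)3-catalysed acetylation acylates tertiary alcohols quickly at low temperature; acidic conditions are chosen because base would close the iodohydrin to the oxirane.

Step 18
Reactants: 19 (4S,5R)-5-[(1S)-1-bromo-3-{[tert-butyl(dimethyl)silyl]oxy}propyl]-5-methyl-4-(2-methyl-1,3-dioxolan-2-yl)cyclopent-2-en-1-one; 33 (1R,4S)-4-bromo-1-(iodomethyl)-3,3-dimethylcyclohexyl acetate
Product: 34 (1S,4S)-4-bromo-1-{[(1R,2S,3R)-3-[(1S)-1-bromo-3-{[tert-butyl(dimethyl)silyl]oxy}propyl]-3-methyl-2-(2-methyl-1,3-dioxolan-2-yl)-4-oxocyclopentyl]methyl}-3,3-dimethylcyclohexyl acetate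
Conditions: (Me3Si)3SiH (slow addition), AIBN, PhH, 80 °C; 33 in excess
Reagents that add atoms: none
Why: Giese reaction: the silyl radical abstracts iodine much faster than a secondary bromine, and the nucleophilic primary radical adds to the unsubstituted β-carbon of the enone on the face anti to the bulky dioxolanyl group at C-4, setting the linker trans to it; the α-keto radical is then reduced by the silane. Slow addition of the silane and excess 33 favour addition over premature reduction and over 1,2-acetoxy shift.

Step 19
Reactants: 34 (1S,4S)-4-bromo-1-{[(1R,2S,3R)-3-[(1S)-1-bromo-3-{[tert-butyl(dimethyl)silyl]oxy}propyl]-3-methyl-2-(2-methyl-1,3-dioxolan-2-yl)-4-oxocyclopentyl]methyl}-3,3-dimethylcyclohexyl acetate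
Product: 36 (1S,4S)-4-bromo-1-{[(1R,4R,5S)-4-[(1S)-1-bromo-3-{[tert-butyl(dimethyl)silyl]oxy}propyl]-4-methyl-5-(2-methyl-1,3-dioxolan-2-yl)-3-{[(trifluoromethyl)sulfonyl]oxy}cyclopent-2-en-1-yl]methyl}-3,3-dimethylcyclohexyl acetate, via potassium enolate 35 (not isolated)
Conditions: KN(SiMe3)2 (1.05 equiv), THF, −78 °C; then PhNTf2
Reagents that add atoms: N-phenylbis(trifluoromethanesulfonimide), O=S(=O)(N(c1ccccc1)S(=O)(=O)C(F)(F)F)C(F)(F)F
Why: Regiospecific enolisation (the other α-carbon is quaternary) with one equivalent of base at −78 °C, where the ketone is deprotonated in preference to the acetate, followed by O-triflation.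

Step 20
Reactants: 36 (1S,4S)-4-bromo-1-{[(1R,4R,5S)-4-[(1S)-1-bromo-3-{[tert-butyl(dimethyl)silyl]oxy}propyl]-4-methyl-5-(2-methyl-1,3-dioxolan-2-yl)-3-{[(trifluoromethyl)sulfonyl]oxy}cyclopent-2-en-1-yl]methyl}-3,3-dimethylcyclohexyl acetate
Product: 37 (1S,4S)-4-bromo-1-{[(1R,4S,5S)-4-[(1S)-1-bromo-3-{[tert-butyl(dimethyl)silyl]oxy}propyl]-4-methyl-5-(2-methyl-1,3-dioxolan-2-yl)cyclopent-2-en-1-yl]methyl}-3,3-dimethylcyclohexyl acetate
Conditions: Pd(OAc)2 (5 mol%), PPh3, HCO2H, n-Bu3N, DMF, 60 °C
Reagents that add atoms: none
Why: Palladium-catalysed formate reduction of the enol triflate (hydride from decarboxylation of formate) gives the alkene; the secondary bromides do not react with the zerovalent palladium phosphine catalyst.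

Step 21
Reactants: 37 (1S,4S)-4-bromo-1-{[(1R,4S,5S)-4-[(1S)-1-bromo-3-{[tert-butyl(dimethyl)silyl]oxy}propyl]-4-methyl-5-(2-methyl-1,3-dioxolan-2-yl)cyclopent-2-en-1-yl]methyl}-3,3-dimethylcyclohexyl acetate
Product: 38 (1S,4S)-4-bromo-1-{[(1S,2S,3S)-3-[(1S)-1-bromo-3-{[tert-butyl(dimethyl)silyl]oxy}propyl]-3-methyl-2-(2-methyl-1,3-dioxolan-2-yl)cyclopentyl]methyl}-3,3-dimethylcyclohexyl acetate
Conditions: 2-NO2C6H4SO2NHNH2, Et3N, CH2Cl2, rt
Reagents that add atoms: none
Why: Diimide, generated from the sulfonyl hydrazide, delivers H2 syn to the cis-disubstituted cyclopentene without touching C–Br bonds, ketal, silyl ether or ester; no stereocentre is created.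

Step 22
Reactants: 38 (1S,4S)-4-bromo-1-{[(1S,2S,3S)-3-[(1S)-1-bromo-3-{[tert-butyl(dimethyl)silyl]oxy}propyl]-3-methyl-2-(2-methyl-1,3-dioxolan-2-yl)cyclopentyl]methyl}-3,3-dimethylcyclohexyl acetate
Product: 39 (1S,4S)-1-{[(1S,2S,3S)-2-acetyl-3-[(1S)-1-bromo-3-hydroxypropyl]-3-methylcyclopentyl]methyl}-4-bromo-3,3-dimethylcyclohexyl acetate
Conditions: 2 M HCl, THF, rt
Reagents that add atoms: water, O
Why: Aqueous acid removes the primary silyl ether and hydrolyses the dioxolane in one operation while the tertiary acetate survives. The centre alpha to the liberated ketone already has its more stable configuration (acetyl trans to the linker and to the bromoalkyl arm), so acid cannot erode it.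

Step 23
Reactants: 39 (1S,4S)-1-{[(1S,2S,3S)-2-acetyl-3-[(1S)-1-bromo-3-hydroxypropyl]-3-methylcyclopentyl]methyl}-4-bromo-3,3-dimethylcyclohexyl acetate
Product: 40 (1S,4S)-1-{[(1S,2S,3S)-2-acetyl-3-[(1S)-1-bromo-3-iodopropyl]-3-methylcyclopentyl]methyl}-4-bromo-3,3-dimethylcyclohexyl acetate
Conditions: I2, PPh3, imidazole, CH2Cl2, 0 °C
Reagents that add atoms: iodine, II
Why: Appel-type iodination of the primary alcohol; the ketone and the hindered secondary bromides are inert.

Step 24
Reactants: 40 (1S,4S)-1-{[(1S,2S,3S)-2-acetyl-3-[(1S)-1-bromo-3-iodopropyl]-3-methylcyclopentyl]methyl}-4-bromo-3,3-dimethylcyclohexyl acetate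
Product: 41 (1S,4S)-4-bromo-1-{[(1S,3aS,4S,7R,7aS)-4-bromo-7-hydroxy-3a,7-dimethyloctahydro-1H-inden-1-yl]methyl}-3,3-dimethylcyclohexyl acetate
Conditions: SmI2 (2.2 equiv), HMPA, THF, −78 → −40 °C
Reagents that add atoms: none
Why: Intramolecular SmI2 Barbier reaction: electron transfer cleaves the primary C–I bond far faster than the neopentyl-type secondary C–Br bonds at low temperature, and the carbon nucleophile adds to the methyl ketone through a six-membered chair. The ketone methyl takes the equatorial position to avoid a 1,3-diaxial clash with the angular methyl, so oxygen ends axial and cis to the angular methyl; the fusion is trans because the two arms are trans on ring C.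

## Compound list

1 | 2,2,6-trimethyl-4H-1,3-dioxin-4-one | CC1=CC(=O)OC(C)(C)O1 | starting material
2 | trans-2,5-dimethylpyrrolidine (one enantiomer; the SMILES of 2, 4, 6, 8 and 9 omit the configuration of the pyrrolidine) | CC1CCC(C)N1 | starting material
3 | acetylketene | CC(=O)C=C=O | intermediate
4 | 1-(trans-2,5-dimethylpyrrolidin-1-yl)butane-1,3-dione | CC(=O)CC(=O)N1C(C)CCC1C | intermediate
5 | ethane-1,2-diol | OCCO | starting material
6 | 1-(trans-2,5-dimethylpyrrolidin-1-yl)-2-(2-methyl-1,3-dioxolan-2-yl)ethan-1-one | CC1(CC(=O)N2C(C)CCC2C)OCCO1 | intermediate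
7 | ethene | C=C | starting material
8 | trans-2,5-dimethyl-1-[2-(2-methyl-1,3-dioxolan-2-yl)ethenylidene]pyrrolidin-1-ium triflate (keteniminium salt) | CC1CCC(C)[N+]1=C=CC1(C)OCCO1.[O-]S(=O)(=O)C(F)(F)F | intermediate
9 | trans-2,5-dimethyl-1-[(2S)-2-(2-methyl-1,3-dioxolan-2-yl)cyclobutylidene]pyrrolidin-1-ium triflate | CC1CCC(C)[N+]1=C1CC[C@@H]1C1(C)OCCO1.[O-]S(=O)(=O)C(F)(F)F | intermediate
10 | (2S)-2-(2-methyl-1,3-dioxolan-2-yl)cyclobutan-1-one | O=C1CC[C@@H]1C1(C)OCCO1 | intermediate
11 | pent-3-yn-1-ol | CC#CCCO | starting material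
12 | tert-butyl(dimethyl)(pent-3-yn-1-yloxy)silane | CC#CCCO[Si](C)(C)C(C)(C)C | intermediate
13 | chlorobis(cyclopentadienyl)zirconium alkenyl from 12, Zr on the methyl-bearing carbon and trans to the CH2 chain | C/C(=C\CCO[Si](C)(C)C(C)(C)C)[Zr](Cl)(C1C=CC=C1)C1C=CC=C1 | intermediate
14 | tert-butyl{[(3E)-4-iodopent-3-en-1-yl]oxy}dimethylsilane | C/C(I)=C\CCO[Si](C)(C)C(C)(C)C | intermediate
15 | alkenyllithium from 14 (lithium in place of iodine, geometry retained) | [Li]/C(C)=C/CCO[Si](C)(C)C(C)(C)C | intermediate
16 | (1R,2S)-1-[(2E)-5-{[tert-butyl(dimethyl)silyl]oxy}pent-2-en-2-yl]-2-(2-methyl-1,3-dioxolan-2-yl)cyclobutan-1-ol | O[C@]1(/C(C)=C/CCO[Si](C)(C)C(C)(C)C)CC[C@@H]1C2(C)OCCO2 | intermediate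
17 | (2R,3S)-2-[(1S)-1-bromo-3-{[tert-butyl(dimethyl)silyl]oxy}propyl]-2-methyl-3-(2-methyl-1,3-dioxolan-2-yl)cyclopentan-1-one | O=C1CC[C@H](C2(C)OCCO2)[C@@]1(C)[C@@H](Br)CCO[Si](C)(C)C(C)(C)C | intermediate
18 | trimethylsilyl enol ether of 17 (silyloxy on C-1, double bond C-1=C-5) | C[Si](C)(C)OC1=CC[C@H](C2(C)OCCO2)[C@@]1(C)[C@@H](Br)CCO[Si](C)(C)C(C)(C)C | intermediate
19 | (4S,5R)-5-[(1S)-1-bromo-3-{[tert-butyl(dimethyl)silyl]oxy}propyl]-5-methyl-4-(2-methyl-1,3-dioxolan-2-yl)cyclopent-2-en-1-one | O=C1C=C[C@H](C2(C)OCCO2)[C@@]1(C)[C@@H](Br)CCO[Si](C)(C)C(C)(C)C | intermediate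
20 | tert-butyl 3-oxobutanoate | CC(=O)CC(=O)OC(C)(C)C | starting material
21 | 1-bromo-3-methylbut-2-ene | CC(C)=CCBr | starting material
22 | dilithium dianion of 20 | [Li+].[Li+].[CH2-]C(=O)[CH-]C(=O)OC(C)(C)C | intermediate
23 | tert-butyl 7-methyl-3-oxooct-6-enoate | CC(C)=CCCC(=O)CC(=O)OC(C)(C)C | intermediate
24 | tert-butyl rac-(1S,3S)-3-bromo-2,2-dimethyl-6-oxocyclohexane-1-carboxylate (racemic; the enantiomer carried on is drawn) | O=C1CC[C@H](Br)C(C)(C)[C@@H]1C(=O)OC(C)(C)C | intermediate
25 | rac-(1S,3S)-3-bromo-2,2-dimethyl-6-oxocyclohexane-1-carboxylic acid | O=C1CC[C@H](Br)C(C)(C)[C@@H]1C(=O)O | intermediate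
26 | (±)-4-bromo-3,3-dimethylcyclohexan-1-one (the 4S enantiomer is drawn) | O=C1CC[C@H](Br)C(C)(C)C1 | intermediate
27 | potassium enolate of 26 (double bond away from the gem-dimethyl group) | [K+].[O-]C1=CC[C@H](Br)C(C)(C)C1 | intermediate
28 | (±)-4-bromo-5,5-dimethylcyclohex-1-en-1-yl trifluoromethanesulfonate (4S drawn) | O=S(=O)(OC1=CC[C@H](Br)C(C)(C)C1)C(F)(F)F | intermediate
29 | (±)-(4-bromo-5,5-dimethylcyclohex-1-en-1-yl)methanol (4S drawn) | OCC1=CC[C@H](Br)C(C)(C)C1 | intermediate
30 | [(1R,4S,6R)-4-bromo-3,3-dimethyl-7-oxabicyclo[4.1.0]heptan-1-yl]methanol | OC[C@]12CC(C)(C)[C@@H](Br)C[C@H]1O2 | intermediate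
31 | (1R,4S)-4-bromo-1-(hydroxymethyl)-3,3-dimethylcyclohexan-1-ol | OC[C@@]1(O)CC[C@H](Br)C(C)(C)C1 | intermediate
32 | (1R,4S)-4-bromo-1-(iodomethyl)-3,3-dimethylcyclohexan-1-ol | IC[C@@]1(O)CC[C@H](Br)C(C)(C)C1 | intermediate
33 | (1R,4S)-4-bromo-1-(iodomethyl)-3,3-dimethylcyclohexyl acetate | CC(=O)O[C@]1(CI)CC[C@H](Br)C(C)(C)C1 | intermediate
34 | (1S,4S)-4-bromo-1-{[(1R,2S,3R)-3-[(1S)-1-bromo-3-{[tert-butyl(dimethyl)silyl]oxy}propyl]-3-methyl-2-(2-methyl-1,3-dioxolan-2-yl)-4-oxocyclopentyl]methyl}-3,3-dimethylcyclohexyl acetate | CC(=O)O[C@]1(C[C@@H]2CC(=O)[C@](C)([C@@H](Br)CCO[Si](C)(C)C(C)(C)C)[C@H]2C3(C)OCCO3)CC[C@H](Br)C(C)(C)C1 | intermediate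
35 | potassium enolate of 34 | CC(=O)O[C@]1(C[C@@H]2C=C([O-])[C@](C)([C@@H](Br)CCO[Si](C)(C)C(C)(C)C)[C@H]2C3(C)OCCO3)CC[C@H](Br)C(C)(C)C1.[K+] | intermediate
36 | (1S,4S)-4-bromo-1-{[(1R,4R,5S)-4-[(1S)-1-bromo-3-{[tert-butyl(dimethyl)silyl]oxy}propyl]-4-methyl-5-(2-methyl-1,3-dioxolan-2-yl)-3-{[(trifluoromethyl)sulfonyl]oxy}cyclopent-2-en-1-yl]methyl}-3,3-dimethylcyclohexyl acetate | CC(=O)O[C@]1(C[C@@H]2C=C(OS(=O)(=O)C(F)(F)F)[C@](C)([C@@H](Br)CCO[Si](C)(C)C(C)(C)C)[C@H]2C3(C)OCCO3)CC[C@H](Br)C(C)(C)C1 | intermediate
37 | (1S,4S)-4-bromo-1-{[(1R,4S,5S)-4-[(1S)-1-bromo-3-{[tert-butyl(dimethyl)silyl]oxy}propyl]-4-methyl-5-(2-methyl-1,3-dioxolan-2-yl)cyclopent-2-en-1-yl]methyl}-3,3-dimethylcyclohexyl acetate | CC(=O)O[C@]1(C[C@@H]2C=C[C@](C)([C@@H](Br)CCO[Si](C)(C)C(C)(C)C)[C@H]2C3(C)OCCO3)CC[C@H](Br)C(C)(C)C1 | intermediate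
38 | (1S,4S)-4-bromo-1-{[(1S,2S,3S)-3-[(1S)-1-bromo-3-{[tert-butyl(dimethyl)silyl]oxy}propyl]-3-methyl-2-(2-methyl-1,3-dioxolan-2-yl)cyclopentyl]methyl}-3,3-dimethylcyclohexyl acetate | CC(=O)O[C@]1(C[C@@H]2CC[C@](C)([C@@H](Br)CCO[Si](C)(C)C(C)(C)C)[C@H]2C3(C)OCCO3)CC[C@H](Br)C(C)(C)C1 | intermediate
39 | (1S,4S)-1-{[(1S,2S,3S)-2-acetyl-3-[(1S)-1-bromo-3-hydroxypropyl]-3-methylcyclopentyl]methyl}-4-bromo-3,3-dimethylcyclohexyl acetate | CC(=O)O[C@]1(C[C@@H]2CC[C@](C)([C@@H](Br)CCO)[C@H]2C(C)=O)CC[C@H](Br)C(C)(C)C1 | intermediate
40 | (1S,4S)-1-{[(1S,2S,3S)-2-acetyl-3-[(1S)-1-bromo-3-iodopropyl]-3-methylcyclopentyl]methyl}-4-bromo-3,3-dimethylcyclohexyl acetate | CC(=O)O[C@]1(C[C@@H]2CC[C@](C)([C@@H](Br)CCI)[C@H]2C(C)=O)CC[C@H](Br)C(C)(C)C1 | intermediate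
41 | (1S,4S)-4-bromo-1-{[(1S,3aS,4S,7R,7aS)-4-bromo-7-hydroxy-3a,7-dimethyloctahydro-1H-inden-1-yl]methyl}-3,3-dimethylcyclohexyl acetate | CC(=O)O[C@]1(C[C@@H]2CC[C@]3(C)[C@@H](Br)CC[C@@](C)(O)[C@@H]23)CC[C@H](Br)C(C)(C)C1 | target

## Step count and least certain steps

Total: 24 steps. Longest linear sequence: 16 steps (steps 9 to 17, then 18 to 24, from 20 and 21).

**Step 7 (key step).** The likely failure is poor facial selectivity, with the bromonium terminus ending cis to the dioxolane as often as trans, because the two rotamers about the carbinol–alkene bond differ only in modest steric terms. A second possibility is migration of the ring CH2 instead of the dioxolane-bearing CH, since two β-oxygens lower the migratory aptitude of that carbon. Fallback: hand the facial choice to a reagent instead of the substrate. Starting from 16, the bromination is run with N-bromosuccinimide under a chiral catalyst of the kind established for enantioselective halogenative semipinacol ring expansions of alkenylcyclobutanols, either 3,3′-bis(2,4,6-triisopropylphenyl)-1,1′-binaphthyl-2,2′-diyl hydrogen phosphate or hydroquinidine 1,4-phthalazinediyl diether, taking the catalyst antipode (or the hydroquinine pseudoenantiomer) that is matched with 16. The route is rejoined at 17; no new compound is involved.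

**Step 3.** The dioxolane may ionise next to the electron-rich α-triflyloxy enamine, the keteniminium may self-condense because ethene is a weak nucleophile, and the α-centre may epimerise during hydrolysis. Fallback: build the cyclobutanone by oxirane ring expansion instead of cycloaddition, setting out from ethane-1,2-diol 5. Ketalisation of ethyl pyruvate with 5 gives ethyl 2-methyl-1,3-dioxolane-2-carboxylate F1; i-Bu2AlH at −78 °C gives 2-methyl-1,3-dioxolane-2-carbaldehyde F2; Wittig reaction with the ylide from cyclopropyltriphenylphosphonium bromide gives 2-(cyclopropylidenemethyl)-2-methyl-1,3-dioxolane F3. Shi epoxidation (KHSO5 with 1,2:4,5-di-O-isopropylidene-β-D-erythro-2,3-hexodiulo-2,6-pyranose or its enantiomer, chosen for the R oxirane) gives (2R)-2-(2-methyl-1,3-dioxolan-2-yl)-1-oxaspiro[2.2]pentane F4. Et2AlCl-promoted ring expansion with inversion at the oxirane CH rejoins the route at 10.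

**Step 10.** The ketone oxygen may capture the bromonium ion instead of the keto ester carbon (cyclic enol ether), or the keto ester may be brominated at carbon. Fallback: separate ring closure from bromination, setting out from 23. Hg(OTf)2 in MeNO2 closes the ring through carbon, and NaCl work-up gives tert-butyl 3-(chloromercurio)-2,2-dimethyl-6-oxocyclohexane-1-carboxylate F5. Br2 and LiBr in pyridine under oxygen replace mercury by bromine; the radical step is stereorandom, which is harmless because the ester-bearing centre is lost in step 11. The route is rejoined at 24.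

**Step 18.** Addition of a hindered, neopentyl-type radical may be slower than its reduction by the silane; the silyl radical may also attack a C–Br bond, or the β-acetoxy radical may undergo 1,2-acetoxy shift. Fallback: generate the same radical by photoredox decarboxylation, which involves no halogen-abstracting species, setting out from 32. K2CO3 in MeOH closes 32 to (3R,6S)-6-bromo-5,5-dimethyl-1-oxaspiro[2.5]octane F6; vinylmagnesium bromide with CuI opens it at CH2 to (1S,4S)-4-bromo-3,3-dimethyl-1-(prop-2-en-1-yl)cyclohexan-1-ol F7; Ac2O with Sc(OTf)3 gives (1S,4S)-4-bromo-3,3-dimethyl-1-(prop-2-en-1-yl)cyclohexyl acetate F8; RuCl3 with NaIO4 cleaves the alkene to [(1R,4S)-1-(acetyloxy)-4-bromo-3,3-dimethylcyclohexyl]acetic acid F9. Decarboxylative conjugate addition of F9 to 19 with Ir[dF(CF3)ppy]2(dtbbpy)PF6, K2HPO4 and blue light rejoins the route at 34.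

**Step 24.** SmI2 may also reduce a secondary bromide, the organosamarium may displace the bromide three carbons away to a cyclopropane, or the chair may place the methyl rather than the oxygen axial. Fallback: close ring B as an alkene and add water afterwards, setting out from 40. PPh3 in MeCN gives the phosphonium iodide F10 (Ph3P+ in place of iodine in 40); NaN(SiMe3)2 in THF brings about an intramolecular Wittig reaction to the ring B cyclohexene F11 (double bond C-6=C-7, methyl on C-7). Oxymercuration with Hg(OAc)2 in aqueous THF followed by NaBH4 rejoins the route at 41: mercury should add to the face away from the angular methyl and water trans-diaxially at the tertiary carbon, giving the axial hydroxyl cis to the angular methyl.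

## Further compounds

F0 | step 7 | none | none
F1 | step 3 | ethyl 2-methyl-1,3-dioxolane-2-carboxylate | CCOC(=O)C1(C)OCCO1
F2 | step 3 | 2-methyl-1,3-dioxolane-2-carbaldehyde | CC1(C=O)OCCO1
F3 | step 3 | 2-(cyclopropylidenemethyl)-2-methyl-1,3-dioxolane | CC1(C=C2CC2)OCCO1
F4 | step 3 | (2R)-2-(2-methyl-1,3-dioxolan-2-yl)-1-oxaspiro[2.2]pentane | CC1(OCCO1)[C@@H]2OC23CC3
F5 | step 10 | tert-butyl 3-(chloromercurio)-2,2-dimethyl-6-oxocyclohexane-1-carboxylate (racemic) | CC(C)(C)OC(=O)C1C(=O)CCC([Hg]Cl)C1(C)C
F6 | step 18 | (3R,6S)-6-bromo-5,5-dimethyl-1-oxaspiro[2.5]octane | C1O[C@@]12CC[C@H](Br)C(C)(C)C2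
F7 | step 18 | (1S,4S)-4-bromo-3,3-dimethyl-1-(prop-2-en-1-yl)cyclohexan-1-ol | C=CC[C@@]1(O)CC[C@H](Br)C(C)(C)C1
F8 | step 18 | (1S,4S)-4-bromo-3,3-dimethyl-1-(prop-2-en-1-yl)cyclohexyl acetate | C=CC[C@@]1(OC(C)=O)CC[C@H](Br)C(C)(C)C1
F9 | step 18 | [(1R,4S)-1-(acetyloxy)-4-bromo-3,3-dimethylcyclohexyl]acetic acid | OC(=O)C[C@@]1(OC(C)=O)CC[C@H](Br)C(C)(C)C1
F10 | step 24 | triphenylphosphonium iodide from 40 (Ph3P+ in place of iodine) | CC(=O)O[C@]1(C[C@@H]2CC[C@](C)([C@@H](Br)CC[P+](c3ccccc3)(c3ccccc3)c3ccccc3)[C@H]2C(C)=O)CC[C@H](Br)C(C)(C)C1.[I-]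
F11 | step 24 | ring B cyclohexene: 41 with a C-6=C-7 double bond in place of H and OH | CC(=O)O[C@]1(C[C@@H]2CC[C@]3(C)[C@@H](Br)CC=C(C)[C@@H]23)CC[C@H](Br)C(C)(C)C1
A1 | alternative 1 | ring B cyclohexene diacetate with a formyl group on the quaternary carbon | CC(=O)O[C@]1(C[C@H](COCc2ccc(OC)cc2)[C@@H]3[C@@H](OC(C)=O)C=C[C@@H](OC(C)=O)[C@@]3(C)C=O)CC[C@H](Br)C(C)(C)C1
A2 | alternative 1 | (E)-2-methyl enal carrying ring A and a p-methoxybenzyl ether arm | CC(=O)O[C@]1(C[C@H](COCc2ccc(OC)cc2)/C=C(\C)C=O)CC[C@H](Br)C(C)(C)C1
A3 | alternative 1 | (1E,3E)-buta-1,3-diene-1,4-diyl diacetate | CC(=O)O/C=C/C=C/OC(C)=O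
A4 | alternative 1 | diethylaluminium chloride | CC[Al](Cl)CC
A5 | alternative 2 | trans-2-allyl-2-methyl-3-alkenylcyclohexanone monoketal carrying ring A | O=C1CCC2(OCCO2)[C@@H](C(=C)C[C@@]3(O[Si](CC)(CC)CC)CC[C@H](Br)C(C)(C)C3)[C@]1(C)CC=C
A6 | alternative 2 | 7-methyl-1,4-dioxaspiro[4.5]dec-6-en-8-one | CC1=CC2(CCC1=O)OCCO2
A7 | alternative 2 | ring A alkyne: triethylsilyl ether of (1S,4S)-4-bromo-3,3-dimethyl-1-(prop-2-yn-1-yl)cyclohexan-1-ol | C#CC[C@@]1(O[Si](CC)(CC)CC)CC[C@H](Br)C(C)(C)C1
A8 | alternative 2 | internal diisobutylalkenylaluminium from A7 | C=C(C[C@@]1(O[Si](CC)(CC)CC)CC[C@H](Br)C(C)(C)C1)[Al](CC(C)C)CC(C)C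
A9 | alternative 2 | copper bis(triflate) | [Cu+2].[O-]S(=O)(=O)C(F)(F)F.[O-]S(=O)(=O)C(F)(F)F
A10 | alternative 3 | 4-acetoxy-4-(hydrindanylmethyl)cyclohex-2-en-1-one | CC(=O)O[C@]1(C[C@@H]2CC[C@]3(C)[C@@H](Br)CC[C@@](C)(O[Si](C)(C)C)[C@@H]23)C=CC(=O)CC1
A11 | alternative 3 | α-acetoxy aldehyde carrying the silylated hydrindane (α-centre undefined) | CC(=O)OC(C=O)C[C@@H]1CC[C@]2(C)[C@@H](Br)CC[C@@](C)(O[Si](C)(C)C)[C@@H]12
A12 | alternative 3 | methyl vinyl ketone | CC(=O)C=C
A13 | alternative 3 | 2-amino-3-phenylpropanoic acid (one enantiomer of phenylalanine; its hand is not drawn) | NC(Cc1ccccc1)C(=O)O
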